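**Retrosynthetic overview**
1. 10-Acetylirciformonin B comes from chemoselective C10 acetylation of diol 20. Diol 20 comes from Ni-electrocatalytic decarboxylative alkenylation (C6–C7) of (E)-vinyl iodide 17 with redox-active ester (RAE) 19.
2. Iodide 17 comes from Ru cross-metathesis (C11=C12) of chiral vinyl carbinol 16 with carbinol 8. C10 of 16 comes from (S)-epichlorohydrin (acetylide opening, epoxide, sulfonium-ylide homologation, Zr-carboalumination).
3. Carbinol 8 comes from photoredox/Cr addition of a homoallyl radical (RAE 7) to aldehyde 4 (C14–C15 bond). C15 is set by Felkin control from the quaternary centre, which comes from (S)-linalool.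
4. The γ-lactone is formed first (step 2, from linalool). The furan is carried in intact from 18. No other ring is formed.

Assumptions: "irciformonin B" is the 10-OH parent. (S)-Linalool, (S)-epichlorohydrin, 4-methylpent-4-enoic acid and 3-(furan-3-yl)propanoic acid are purchasable.

**Step 1**
Reactants: 1 (S)-linalool
Product: 2 (5S)-5-methyl-5-vinyltetrahydrofuran-2-ol (lactol; open form (S)-4-hydroxy-4-methylhex-5-enal)
Conditions: OsO4 (2 mol %), NaIO4 (2.1 equiv), 2,6-lutidine, dioxane/H2O 3:1, rt
Reagents that add atoms: NaIO4, [Na+].[O-]I(=O)(=O)=O (source of the aldehyde O; OsO4 is catalytic)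
Why: Lemieux–Johnson cleavage with only 2.1 equiv periodate consumes the electron-rich trisubstituted alkene and leaves the hindered vinyl group. The tertiary carbinol stereocentre is untouched, and the aldehyde closes to the lactol.

**Step 2**
Reactants: 2
Product: 3 (5S)-5-methyl-5-vinyldihydrofuran-2(3H)-one
Conditions: TEMPO (10 mol %), PhI(OAc)2 (1.5 equiv), CH2Cl2, rt
Reagents that add atoms: none
Why: TEMPO/BAIB oxidation of the lactol to the γ-lactone; the quaternary centre cannot epimerise.

**Step 3**
Reactants: 3
Product: 4 (5S)-5-methyl-2-oxotetrahydrofuran-5-carbaldehyde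
Conditions: O3, CH2Cl2, −78 °C; then Me2S, −78 °C to rt
Reagents that add atoms: ozone, [O-][O+]=O
Why: Ozonolysis of the monosubstituted vinyl group gives the α-quaternary aldehyde while the lactone and stereocentre survive.

**Step 4**
Reactants: 5 4-methylpent-4-enoic acid; 6 N-hydroxyphthalimide
Product: 7 1,3-dioxoisoindolin-2-yl 4-methylpent-4-enoate
Conditions: DIC (1.1 equiv), DMAP (10 mol %), CH2Cl2, rt
Reagents that add atoms: none
Why: Steglich-type esterification gives the redox-active ester, a precursor of the 3-methylbut-3-enyl radical.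

**Step 5**
Reactants: 4; 7
Product: 8 (5S)-5-[(1R)-1-hydroxy-4-methylpent-4-en-1-yl]-5-methyldihydrofuran-2(3H)-one
Conditions: CrCl3 (10 mol %), 4,4′-di-tBu-bipyridine (10 mol %), 4CzIPN (2 mol %), Hantzsch ester (1.5 equiv), TMSCl (2 equiv), MeCN, blue LEDs, rt, 16 h; then 1 M HCl/THF
Reagents that add atoms: none (the TMS ether is cleaved on workup)
Why: Proposed new method: the photocatalyst radical anion reduces the RAE, which loses CO2 and phthalimide to give the primary homoallyl radical. Cr(II) traps it as a non-basic alkyl-Cr(III) that adds chemoselectively to the aldehyde over the lactone, and TMSCl releases the Cr(III) alkoxide. C15 is set by polar Felkin–Anh attack anti to the ring C–O bond of the (S) quaternary carbon, giving the (R) alcohol. The closest known reactions are dual photoredox/Cr NHK-type allylation of aldehydes and Cr Barbier alkylation; what is new is an unactivated primary alkyl radical adding to an α-quaternary α-acyloxy aldehyde with substrate-controlled diastereoselectivity.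

**Step 6**
Reactants: 9 (S)-epichlorohydrin; 10 trimethylsilylacetylene
Product: 11 (2S)-1-chloro-5-(trimethylsilyl)pent-4-yn-2-ol
Conditions: n-BuLi, then BF3·OEt2, THF, −78 °C
Reagents that add atoms: none (10 is the reactant)
Why: BF3-mediated acetylide opening (Yamaguchi–Hirao) occurs at the terminal epoxide carbon, so the C10 carbinol stereocentre is never touched.

**Step 7**
Reactants: 11
Product: 12 (2S)-trimethyl[3-(oxiran-2-yl)prop-1-yn-1-yl]silane
Conditions: NaH (1.2 equiv), THF, 0 °C to rt
Reagents that add atoms: none
Why: Intramolecular Williamson (3-exo-tet) closure at the CH2Cl carbon keeps the C–O bond at the stereocentre, and the TMS-alkyne survives.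

**Step 8**
Reactants: 12; 13 trimethylsulfonium iodide
Product: 14 (3S)-7-(trimethylsilyl)hept-1-en-6-yn-3-ol
Conditions: 13 (4 equiv), n-BuLi (3.8 equiv), THF, −10 °C; add 12; −10 °C to rt
Reagents that add atoms: none (13 is the reactant)
Why: Alcaraz sulfonium-ylide epoxide-to-allylic-alcohol homologation attacks the terminal CH2 and builds the vinyl group, leaving the carbinol stereocentre untouched.

**Step 9**
Reactants: 14
Product: 15 (3S)-hept-1-en-6-yn-3-ol
Conditions: K2CO3 (0.3 equiv), MeOH, rt
Reagents that add atoms: none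
Why: Base-mediated protodesilylation of the alkynyl-TMS.

**Step 10**
Reactants: 15
Product: 16 (3S,6E)-7-iodo-6-methylhepta-1,6-dien-3-ol
Conditions: (i) Me3Al (3.5 equiv), Cp2ZrCl2 (0.3 equiv), ClCH2CH2Cl, 0 °C to rt; (ii) I2 (1.5 equiv), THF, −30 °C
Reagents that add atoms: Me3Al, C[Al](C)C; I2, II
Why: Negishi Zr-catalysed methylalumination is a syn-addition that places Me on the internal alkyne carbon and Al on the terminal carbon; iodination with retention then gives the (E)-trisubstituted vinyl iodide, with the alkyne reacting in preference to the vinyl group.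

**Step 11**
Reactants: 16 (3 equiv); 8
Product: 17 (5S)-5-[(1R,4E,6S,8E)-1,6-dihydroxy-9-iodo-4,8-dimethylnona-4,8-dien-1-yl]-5-methyldihydrofuran-2(3H)-one
Conditions: Hoveyda–Grubbs II (5 mol %), CH2Cl2 (0.05 M), 40 °C, 16 h
Reagents that add atoms: none
Why: Ru cross-metathesis of the reactive monosubstituted vinyl carbinol with the 1,1-disubstituted alkene forms the E-trisubstituted C11=C12 alkene (Z isomer removed by chromatography), while the vinyl iodide is inert and all three stereocentres are spectators.

**Step 12**
Reactants: 18 3-(furan-3-yl)propanoic acid; 6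
Product: 19 1,3-dioxoisoindolin-2-yl 3-(furan-3-yl)propanoate
Conditions: DIC (1.1 equiv), DMAP (10 mol %), CH2Cl2, rt
Reagents that add atoms: none
Why: Steglich-type esterification gives the RAE, a precursor of the 2-(furan-3-yl)ethyl radical.

**Step 13**
Reactants: 17; 19 (2.5 equiv)
Product: 20 (5S)-5-[(1R,4E,6S,8E)-11-(furan-3-yl)-1,6-dihydroxy-4,8-dimethylundeca-4,8-dien-1-yl]-5-methyldihydrofuran-2(3H)-one
Conditions: NiBr2·diglyme (10 mol %), 4,4′-di-tBu-bipyridine (10 mol %), nBu4NBF4, DMA, undivided cell, Zn anode/carbon cathode, 3 mA, rt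
Reagents that add atoms: none
Why: Ni-electrocatalytic decarboxylative alkenylation (radical capture by an alkenyl-Ni species, then reductive elimination) forms the C6–C7 bond with retention of the E vinyl-iodide geometry, and free alcohols, lactone and furan are tolerated.

**Step 14**
Reactants: 20
Product: 21 10-acetylirciformonin B
Conditions: Ac2O (1.1 equiv), pyridine (3 equiv), DMAP (5 mol %), CH2Cl2, −20 °C
Reagents that add atoms: acetic anhydride, CC(=O)OC(C)=O
Why: The secondary allylic C10–OH is far less hindered than the C15–OH beside the quaternary centre, so limiting Ac2O at low temperature acylates C10 selectively with no change at any stereocentre.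

**Compound list**
1 | (S)-linalool | C=C[C@@](C)(O)CCC=C(C)C | starting material
2 | (5S)-5-methyl-5-vinyltetrahydrofuran-2-ol (lactol, anomeric mixture) | C=C[C@]1(C)CCC(O)O1 | intermediate
3 | (5S)-5-methyl-5-vinyldihydrofuran-2(3H)-one | C=C[C@]1(C)CCC(=O)O1 | intermediate
4 | (5S)-5-methyl-2-oxotetrahydrofuran-5-carbaldehyde | O=C[C@]1(C)CCC(=O)O1 | intermediate
5 | 4-methylpent-4-enoic acid | CC(=C)CCC(=O)O | starting material
6 | N-hydroxyphthalimide | O=C1c2ccccc2C(=O)N1O | starting material
7 | 1,3-dioxoisoindolin-2-yl 4-methylpent-4-enoate | CC(=C)CCC(=O)ON1C(=O)c2ccccc2C1=O | intermediate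
8 | (5S)-5-[(1R)-1-hydroxy-4-methylpent-4-en-1-yl]-5-methyldihydrofuran-2(3H)-one | CC(=C)CC[C@@H](O)[C@]1(C)CCC(=O)O1 | intermediate
9 | (S)-epichlorohydrin | ClC[C@@H]1CO1 | starting material
10 | trimethylsilylacetylene | C[Si](C)(C)C#C | starting material
11 | (2S)-1-chloro-5-(trimethylsilyl)pent-4-yn-2-ol | C[Si](C)(C)C#CC[C@H](O)CCl | intermediate
12 | (2S)-trimethyl[3-(oxiran-2-yl)prop-1-yn-1-yl]silane | C[Si](C)(C)C#CC[C@H]1CO1 | intermediate
13 | trimethylsulfonium iodide | C[S+](C)C.[I-] | starting material
14 | (3S)-7-(trimethylsilyl)hept-1-en-6-yn-3-ol | C=C[C@@H](O)CC#C[Si](C)(C)C | intermediate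
15 | (3S)-hept-1-en-6-yn-3-ol | C=C[C@@H](O)CC#C | intermediate
16 | (3S,6E)-7-iodo-6-methylhepta-1,6-dien-3-ol | C=C[C@@H](O)C/C(C)=C/I | intermediate
17 | (5S)-5-[(1R,4E,6S,8E)-1,6-dihydroxy-9-iodo-4,8-dimethylnona-4,8-dien-1-yl]-5-methyldihydrofuran-2(3H)-one | O[C@H](/C=C(\C)CC[C@@H](O)[C@]1(C)CCC(=O)O1)C/C(C)=C/I | intermediate
18 | 3-(furan-3-yl)propanoic acid | OC(=O)CCc1ccoc1 | starting material
19 | 1,3-dioxoisoindolin-2-yl 3-(furan-3-yl)propanoate | O=C(CCc1ccoc1)ON1C(=O)c2ccccc2C1=O | intermediate
20 | (5S)-5-[(1R,4E,6S,8E)-11-(furan-3-yl)-1,6-dihydroxy-4,8-dimethylundeca-4,8-dien-1-yl]-5-methyldihydrofuran-2(3H)-one | O[C@H](/C=C(\C)CC[C@@H](O)[C@]1(C)CCC(=O)O1)C/C(C)=C/CCc1ccoc1 | intermediate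
21 | 10-acetylirciformonin B | CC(=O)O[C@H](/C=C(\C)CC[C@@H](O)[C@]1(C)CCC(=O)O1)C/C(C)=C/CCc1ccoc1 | target

**Totals**
Total steps: 14. Longest linear sequence: 8 (9 → 11 → 12 → 14 → 15 → 16 → 17 → 20 → 21, i.e. steps 6–11, 13, 14).

**Three steps most likely to fail**
1. **Step 5 (proposed new Cr/photoredox addition).** Risks are hydrodecarboxylation, protonation of the alkyl-Cr, Cr-alkoxide translactonisation, and low Felkin selectivity. Fallback: add 3-methylbut-3-enylmagnesium bromide/CeCl3 to aldehyde 4 at −78 °C (organocerium, chemoselective for the aldehyde over the lactone) and separate the diastereomers.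
2. **Step 11 (trisubstituted cross-metathesis).** Risks are E/Z ratio, yield and diol dimerisation. Fallback: TBS-protect 15, selectively ozonolyse the vinyl group (the terminal alkyne survives), add isopropenylMgBr, and run a Johnson–Claisen rearrangement (E-selective) to the homoallyl ester. Hydrolyse to the acid, convert to the RAE, couple to aldehyde 4 as in step 5, then do the carboalumination and Ni coupling.
3. **Step 13 (Ni-electrocatalytic coupling on a polyfunctional substrate).** Risks are allylic-alcohol ionisation and furan or lactone sensitivity. Fallback: bis-TES-protect 17 and run a Pd-PEPPSI Negishi coupling with 2-(furan-3-yl)ethylzinc bromide, then remove the TES groups.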